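The trans-hydroazulene is cut at the C1–C5 bond, which joins quaternary C1 to ring-fusion carbon C5 and is shared by the five- and seven-membered rings. The feature exploited is that oxygen-bearing C6 sits beside C5 in the seven-membered ring. In one base-induced semipinacol shift, C1 moves from carbinol C6 to mesylate-bearing C5 of an all-syn cis-decalin 4,5,6-triol 5-mesylate (C9 ketal): one six-membered ring contracts to the cyclopentane, the other expands to the cycloheptanone, and the trans ring fusion is set at C5. Directed C6 reduction, O4 vanilloylation, unveiling of C8=C9 and α-epoxidation finish the target.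

Key step: step 9

Remarks and assumptions
- Numbering: all bicyclic compounds, decalins included, carry the numbering of the target. C1 is the methyl-bearing quaternary carbon, then C2, C3, C4 (isopropyl and oxygen), C5, C6 (oxygen), C7, C8 (methyl), C9, C10. β is the face of the C1 methyl, α the opposite face. The decalin rings are C1–C2–C3–C4–C5–C6 and C1–C6–C7–C8–C9–C10. In the hydroazulenes the five-membered ring is C1–C5 and the seven-membered ring is C1, C5–C10.
- Assumption: the chiral-imine Michael addition of step 3 follows its usual sense of induction, so the (R)-amine gives the (R)-configured quaternary carbon.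
- Compounds 3, 4, 7, 8 and 9 are used as stereoisomer mixtures at the CH–CH3 carbons. These converge in step 4, and C8 becomes sp2 in step 16.

Step 1
Reactants: 1 2,5-dimethyl-1,4-benzoquinone
Product: 3 2,5-dimethylcyclohexane-1,4-diol (stereoisomer mixture), via 2,5-dimethylhydroquinone 2 (not isolated)
Conditions: H2 (60 bar), 5% Rh/Al2O3, EtOH, 60 °C
Reagents that add atoms: none
Why: Heterogeneous catalytic hydrogenation should first reduce the quinone to the hydroquinone and then saturate the electron-rich ring over rhodium; the stereoisomer mixture does not matter because all ring stereocentres are erased or equilibrated in steps 2 to 4.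

Step 2
Reactants: 3 2,5-dimethylcyclohexane-1,4-diol
Product: 4 2,5-dimethylcyclohexane-1,4-dione (cis/trans mixture)
Conditions: NaOCl (aq), AcOH, 20 °C
Reagents that add atoms: none
Why: Hypochlorite oxidation of secondary alcohols in acetic acid (Stevens oxidation) should turn both carbinols into ketones, and the α-methyl centres remain freely epimerisable.

Step 3
Reactants: 4 2,5-dimethylcyclohexane-1,4-dione, 5 (R)-1-phenylethylamine, 6 methyl vinyl ketone
Product: 9 (2R)-2,5-dimethyl-2-(3-oxobutyl)cyclohexane-1,4-dione (both epimers at the second methyl-bearing carbon), via mono-imine 7 (not isolated), via Michael adduct imine 8 (not isolated)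
Conditions: 5 (1.0 equiv), 4 (2 equiv, excess recovered), TsOH (cat.), toluene, Dean–Stark, reflux; then 6, THF, 40 °C; then 10% aq. AcOH, 23 °C
Reagents that add atoms: methyl vinyl ketone CC(=O)C=C; water O
Why: Chiral-imine asymmetric Michael addition: the more substituted secondary enamine tautomer of 7 adds to the enone in a compact aza-ene-type transition state on the face not shielded by the phenyl group of the auxiliary, which sets the quaternary centre as R, and mild acid hydrolysis of 8 frees the ketone and the amine.

Step 4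
Reactants: 9 (2R)-2,5-dimethyl-2-(3-oxobutyl)cyclohexane-1,4-dione
Product: 11 (4aR,7S)-4a,7-dimethyl-4,4a,7,8-tetrahydronaphthalene-2,6(3H,5H)-dione, via bicyclic ketol 10 (not isolated)
Conditions: NaOMe (cat.), MeOH, 60 °C
Reagents that add atoms: none
Why: The Robinson annulation is completed by intramolecular aldol addition of the methyl ketone enolate to the ring carbonyl next to the quaternary carbon and irreversible E1cB dehydration of ketol 10 (other ketols revert), while methoxide equilibrates the C8 methyl to the equatorial position cis to the C1 methyl.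

Step 5
Reactants: 11 the enedione, 12 ethylene glycol
Product: 13 (4aR,7S)-6,6-ethylenedioxy-4a,7-dimethyl-4,4a,5,6,7,8-hexahydronaphthalen-2(3H)-one
Conditions: TsOH (cat.), benzene, Dean–Stark, reflux, stopped at the mono-acetal
Reagents that add atoms: ethylene glycol OCCO
Why: Acid-catalysed acetalisation is chemoselective for the saturated C9 ketone because the conjugated C4 carbonyl is less electrophilic and forms its acetal much more slowly, as in the usual mono-protection of octalenediones.

Step 6
Reactants: 13 the enone acetal, 14 isopropylmagnesium chloride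
Product: 15 the 4β-hydroxy-4α-isopropyl allylic alcohol (C5=C6 alkene; C9 acetal; 1β- and 8β-methyl)
Conditions: CeCl3 (anhydrous), THF, −78 → 0 °C; aq. NH4Cl
Reagents that add atoms: isopropylmagnesium chloride CC(C)[Mg]Cl
Why: Organocerium 1,2-addition suppresses enolisation and conjugate addition, and the bulky isopropyl group attacks C4 from the α face, anti to the angular C1 methyl, which sets the 4β-hydroxyl.

Step 7
Reactants: 15 the allylic alcohol, 16 osmium tetroxide
Product: 18 the all-syn 4β,5β,6β-triol (cis-fused decalin; C9 acetal), via osmate ester TMEDA complex 17 (not isolated)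
Conditions: OsO4 (1.05 equiv), TMEDA (1.1 equiv), CH2Cl2, −78 °C; then aq. Na2SO3, THF, 60 °C
Reagents that add atoms: osmium tetroxide O=[Os](=O)(=O)=O
Why: Hydroxyl-directed dihydroxylation: the OsO4–TMEDA complex is hydrogen-bonded to the C4 hydroxyl and adds to C5=C6 by [3+2] cycloaddition on the β face syn to that hydroxyl, which sets C5 and C6 and gives the cis-fused all-syn triol after reductive cleavage of 17.

Step 8
Reactants: 18 the all-syn triol, 19 methanesulfonyl chloride
Product: 20 all-syn 2,8a-dihydroxy-2-isopropyl-4a,7-dimethyl-6,6-ethylenedioxydecahydronaphthalen-1-yl methanesulfonate (4β-OH; 5β-OMs; 6β-OH)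
Conditions: Et3N, CH2Cl2, −10 °C
Reagents that add atoms: methanesulfonyl chloride CS(=O)(=O)Cl
Why: Sulfonylation through sulfene is selective for the only secondary hydroxyl, the two tertiary hydroxyls being too hindered to react at low temperature, and no stereocentre is touched.

Step 9
Reactants: 20 the all-syn diol monomesylate
Product: 22 trans-fused 3-hydroxy-3-isopropyl-6,8a-dimethyl-7,7-ethylenedioxyoctahydroazulen-4(1H)-one (4β-OH; 5α-H; C6 ketone), via C6 potassium alkoxide 21 (not isolated)
Conditions: KOt-Bu (1.2 equiv), THF/t-BuOH, −10 → 10 °C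
Reagents that add atoms: none
Why: Deprotonation gives the C6 alkoxide 21, whose oxygen pushes the C6–C1 bond (antiperiplanar to the equatorial C5–OMs bond in the chair with equatorial isopropyl) onto C5 as mesylate leaves, so that C6 becomes the ketone in one concerted 1,2-shift. The closest known reaction type is the base-induced pinacol-type (semipinacol) rearrangement of cyclic cis-1,2-diol monosulfonates, an established way from hydronaphthalenes to hydroazulenones. No ring is closed by cyclisation: the cyclopentane (C1–C2–C3–C4–C5) arises by ring contraction through the new C1–C5 bond and the cycloheptanone (C1, C5–C10) by the matching one-carbon ring expansion. The only new stereocentre, C5, is set by stereospecific backside displacement (inversion at C5, retention at migrating C1), which turns the all-syn array into H5 α, anti to the C1 methyl, i.e. the trans ring fusion. The step needs migration of C1 and not of C7 (possible only from the chair with axial mesylate) or of C3 (pushed by the C4 alkoxide): the equatorial isopropyl group fixes the reactive chair, the fully substituted C1 has the higher migratory aptitude, and both flanking hydroxyls are syn to the mesylate, so no epoxide can form. Low temperature and only a small excess of base limit retro-aldol opening and C5 epimerisation of the β-hydroxy ketone product.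

Step 10
Reactants: 22 the hydroxy ketone
Product: 23 the 4β,6α-diol (3-isopropyl-6,8a-dimethyl-7,7-ethylenedioxydecahydroazulene-3,4-diol; 5α-H)
Conditions: Me4NBH(OAc)3, MeCN/AcOH, −30 → 0 °C
Reagents that add atoms: none
Why: Hydroxyl-directed reduction (Evans–Saksena type): the C4 hydroxyl exchanges for acetate on boron and hydride is delivered intramolecularly to the β face of the C6 carbonyl, the face on which O4 lies, which sets the 6α-hydroxyl (H6 β, trans to H5), while the acetal survives the anhydrous acid at low temperature.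

Step 11
Reactants: 23 the 4β,6α-diol, 24 tert-butyldimethylsilyl triflate
Product: 25 the 6α-O-tert-butyldimethylsilyl ether of 23 (4β-OH free)
Conditions: 2,6-lutidine, CH2Cl2, −78 °C
Reagents that add atoms: tert-butyldimethylsilyl triflate CC(C)(C)[Si](C)(C)OS(=O)(=O)C(F)(F)F
Why: Silyl triflate silylation with a hindered pyridine base protects the secondary C6 hydroxyl selectively, since the tertiary C4 hydroxyl next to the isopropyl group reacts much more slowly at −78 °C.

Step 12
Reactants: 26 vanillic acid, 27 tert-butyldimethylsilyl chloride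
Product: 28 tert-butyldimethylsilyl 4-(tert-butyldimethylsilyloxy)-3-methoxybenzoate
Conditions: 27 (2.2 equiv), imidazole, DMF, 23 °C
Reagents that add atoms: tert-butyldimethylsilyl chloride CC(C)(C)[Si](C)(C)Cl
Why: Imidazole-promoted silylation converts the phenol into its silyl ether and the acid into its silyl ester in one operation.

Step 13
Reactants: 28 the bis-silylated vanillic acid, 29 oxalyl chloride
Product: 30 4-(tert-butyldimethylsilyloxy)-3-methoxybenzoyl chloride
Conditions: DMF (cat.), CH2Cl2, 0 → 23 °C
Reagents that add atoms: oxalyl chloride ClC(=O)C(=O)Cl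
Why: Silyl esters react with the chloroiminium salt formed from oxalyl chloride and DMF (Vilsmeier-type activation) to give acid chlorides under neutral conditions without HCl, so the aryl silyl ether is kept.

Step 14
Reactants: 25 the 6α-O-silyl ether, 30 the aroyl chloride
Product: 32 the 4β-O-[4-(tert-butyldimethylsilyloxy)-3-methoxybenzoyl] ester of 25, via lithium alkoxide 31 (not isolated)
Conditions: n-BuLi (1.05 equiv), THF, −78 °C; then 30, −78 → 0 °C
Reagents that add atoms: 4-(tert-butyldimethylsilyloxy)-3-methoxybenzoyl chloride COc1cc(C(Cl)=O)ccc1O[Si](C)(C)C(C)(C)C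
Why: Acylation of a preformed lithium alkoxide by an aroyl chloride (nucleophilic acyl substitution) is the standard way to esterify a hindered tertiary alcohol, and the lithium counter-ion at low temperature disfavours silyl migration from O6 to O4.

Step 15
Reactants: 32 the ester acetal
Product: 33 the C9 ketone (4β-aroyloxy; 6α-silyloxy)
Conditions: AcOH/THF/H2O (3:1:1), 45 °C
Reagents that add atoms: water O
Why: Mild acid-catalysed acetal hydrolysis unmasks the C9 ketone while the secondary and aryl silyl ethers and the tertiary aryl ester tolerate aqueous acetic acid; any epimerisation at C8 is harmless because C8 becomes sp2 in step 16.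

Step 16
Reactants: 33 the C9 ketone, 34 N-(5-chloropyridin-2-yl)bis(trifluoromethanesulfonyl)imide (Comins' reagent)
Product: 36 the C8=C9 enol triflate (triflate on C9; methyl on C8), via lithium enolate 35 (not isolated)
Conditions: LiN(SiMe3)2 (0.95 equiv), THF, −78 → 23 °C; then 34, −78 → 0 °C
Reagents that add atoms: N-(5-chloropyridin-2-yl)bis(trifluoromethanesulfonyl)imide O=S(=O)(N(c1ccc(Cl)cn1)S(=O)(=O)C(F)(F)F)C(F)(F)F
Why: Thermodynamic enolate formation and O-sulfonylation: with slightly less than one equivalent of base the lithium enolates equilibrate through the residual ketone to the more substituted C8=C9 enolate 35 (C10 is a hindered neopentyl-type position), which the triflimide traps on oxygen.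

Step 17
Reactants: 36 the enol triflate
Product: 37 the C8=C9 alkene (4β-aroyloxy; 6α-silyloxy; aryl silyl ether)
Conditions: Pd(OAc)2 (cat.), PPh3, HCO2H, n-Bu3N, DMF, 60 °C
Reagents that add atoms: none
Why: Palladium-catalysed formate hydrogenolysis of an enol triflate: oxidative addition to zerovalent palladium, formate exchange, decarboxylation and C–H reductive elimination replace the triflate by hydrogen without moving the C8=C9 double bond.

Step 18
Reactants: 37 the bis-silyl alkene
Product: 38 the 4β-O-vanilloyl 6α-hydroxy C8=C9 alkene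
Conditions: Bu4NF, AcOH (1:1), THF, 23 → 40 °C
Reagents that add atoms: none
Why: Fluoride-induced desilylation cleaves both silyl ethers, and buffering with acetic acid keeps the medium non-basic so that the aroyl group does not migrate from O4 to the freed C6 hydroxyl.

Step 19
Reactants: 38 the alkene diol, 39 3-chloroperoxybenzoic acid
Product: 40 CNP0315707.1 (8α,9α-epoxide; 6α-OH; 4β-O-vanilloyl; 5α-H; 1β-methyl)
Conditions: mCPBA, NaHCO3, CH2Cl2, 0 °C
Reagents that add atoms: 3-chloroperoxybenzoic acid O=C(OO)c1cccc(Cl)c1
Why: Prilezhaev epoxidation of the trisubstituted alkene should occur on the α face, which is anti to the angular C1 methyl and is further favoured by hydrogen bonding of the peracid to the 6α-hydroxyl (Henbest-type direction), setting C8 and C9; the electron-poor para-acylated phenol is not attacked under buffered conditions.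

Compound list
1 | 2,5-dimethyl-1,4-benzoquinone | CC1=CC(=O)C(C)=CC1=O | starting material
2 | 2,5-dimethylhydroquinone (formed in the flask) | Cc1cc(O)c(C)cc1O | intermediate
3 | 2,5-dimethylcyclohexane-1,4-diol (stereoisomer mixture) | CC1CC(O)C(C)CC1O | intermediate
4 | 2,5-dimethylcyclohexane-1,4-dione (cis/trans mixture) | CC1CC(=O)C(C)CC1=O | intermediate
5 | (R)-1-phenylethylamine | C[C@@H](N)c1ccccc1 | starting material
6 | methyl vinyl ketone | CC(=O)C=C | starting material
7 | mono-imine of 4 with 5 (formed in the flask) | C[C@@H](N=C1CC(C)C(=O)CC1C)c1ccccc1 | intermediate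
8 | imine of 9 with 5 at the carbonyl next to the quaternary carbon (formed in the flask) | C[C@@H](N=C1CC(C)C(=O)C[C@@]1(C)CCC(C)=O)c1ccccc1 | intermediate
9 | (2R)-2,5-dimethyl-2-(3-oxobutyl)cyclohexane-1,4-dione (epimers at the CH–CH3 carbon) | CC(=O)CC[C@]1(C)CC(=O)C(C)CC1=O | intermediate
10 | bicyclic ketol, 8a-hydroxy-4a,7-dimethyloctahydronaphthalene-2,6-dione (formed in the flask; carbinol and C8 configuration open) | O=C1CC2(O)CC(C)C(=O)C[C@@]2(C)CC1 | intermediate
11 | (4aR,7S)-4a,7-dimethyl-4,4a,7,8-tetrahydronaphthalene-2,6(3H,5H)-dione | O=C1C=C2C[C@H](C)C(=O)C[C@@]2(C)CC1 | intermediate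
12 | ethylene glycol | OCCO | starting material
13 | (4aR,7S)-6,6-ethylenedioxy-4a,7-dimethyl-4,4a,5,6,7,8-hexahydronaphthalen-2(3H)-one | O=C1C=C2C[C@H](C)C3(OCCO3)C[C@@]2(C)CC1 | intermediate
14 | isopropylmagnesium chloride | CC(C)[Mg]Cl | starting material
15 | 4β-hydroxy-4α-isopropyl-1β,8β-dimethyl C5=C6 octalin 9-ethylene acetal | O[C@@]1(C(C)C)CC[C@]2(C)CC3(OCCO3)[C@@H](C)CC2=C1 | intermediate
16 | osmium tetroxide | O=[Os](=O)(=O)=O | starting material
17 | cyclic 5β,6β-osmate ester of 18 with TMEDA on hexavalent osmium (formed in the flask) | O[C@@]1(C(C)C)CC[C@]2(C)CC3(OCCO3)[C@@H](C)C[C@]2(O4)[C@H]1O[Os]4(=O)=O.CN(C)CCN(C)C | intermediate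
18 | all-syn 4β,5β,6β-triol, 2-isopropyl-4a,7-dimethyl-6,6-ethylenedioxydecahydronaphthalene-1,2,8a-triol (cis-fused) | O[C@@]1(C(C)C)CC[C@]2(C)CC3(OCCO3)[C@@H](C)C[C@]2(O)[C@H]1O | intermediate
19 | methanesulfonyl chloride | CS(=O)(=O)Cl | starting material
20 | all-syn 2,8a-dihydroxy-2-isopropyl-4a,7-dimethyl-6,6-ethylenedioxydecahydronaphthalen-1-yl methanesulfonate | O[C@@]1(C(C)C)CC[C@]2(C)CC3(OCCO3)[C@@H](C)C[C@]2(O)[C@H]1OS(C)(=O)=O | intermediate
21 | C6 potassium alkoxide of 20 (formed in the flask) | [K+].O[C@@]1(C(C)C)CC[C@]2(C)CC3(OCCO3)[C@@H](C)C[C@]2([O-])[C@H]1OS(C)(=O)=O | intermediate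
22 | trans-fused 3-hydroxy-3-isopropyl-6,8a-dimethyl-7,7-ethylenedioxyoctahydroazulen-4(1H)-one | O[C@@]1(C(C)C)CC[C@]2(C)CC3(OCCO3)[C@@H](C)CC(=O)[C@H]21 | intermediate
23 | 4β,6α-diol, trans-fused 3-isopropyl-6,8a-dimethyl-7,7-ethylenedioxydecahydroazulene-3,4-diol | O[C@@]1(C(C)C)CC[C@]2(C)CC3(OCCO3)[C@@H](C)C[C@H](O)[C@H]21 | intermediate
24 | tert-butyldimethylsilyl triflate | CC(C)(C)[Si](C)(C)OS(=O)(=O)C(F)(F)F | starting material
25 | 6α-O-tert-butyldimethylsilyl ether of 23 | O[C@@]1(C(C)C)CC[C@]2(C)CC3(OCCO3)[C@@H](C)C[C@H](O[Si](C)(C)C(C)(C)C)[C@H]21 | intermediate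
26 | vanillic acid | COc1cc(C(=O)O)ccc1O | starting material
27 | tert-butyldimethylsilyl chloride | CC(C)(C)[Si](C)(C)Cl | starting material
28 | tert-butyldimethylsilyl 4-(tert-butyldimethylsilyloxy)-3-methoxybenzoate | COc1cc(C(=O)O[Si](C)(C)C(C)(C)C)ccc1O[Si](C)(C)C(C)(C)C | intermediate
29 | oxalyl chloride | ClC(=O)C(=O)Cl | starting material
30 | 4-(tert-butyldimethylsilyloxy)-3-methoxybenzoyl chloride | COc1cc(C(Cl)=O)ccc1O[Si](C)(C)C(C)(C)C | intermediate
31 | C4 lithium alkoxide of 25 (formed in the flask) | [Li+].[O-][C@@]1(C(C)C)CC[C@]2(C)CC3(OCCO3)[C@@H](C)C[C@H](O[Si](C)(C)C(C)(C)C)[C@H]21 | intermediate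
32 | 4β-O-[4-(tert-butyldimethylsilyloxy)-3-methoxybenzoyl] ester of 25 | COc1cc(C(=O)O[C@@]2(C(C)C)CC[C@]3(C)CC4(OCCO4)[C@@H](C)C[C@H](O[Si](C)(C)C(C)(C)C)[C@H]32)ccc1O[Si](C)(C)C(C)(C)C | intermediate
33 | C9 ketone from 32 (C8 drawn with retained configuration) | COc1cc(C(=O)O[C@@]2(C(C)C)CC[C@]3(C)CC(=O)[C@@H](C)C[C@H](O[Si](C)(C)C(C)(C)C)[C@H]32)ccc1O[Si](C)(C)C(C)(C)C | intermediate
34 | N-(5-chloropyridin-2-yl)bis(trifluoromethanesulfonyl)imide | O=S(=O)(N(c1ccc(Cl)cn1)S(=O)(=O)C(F)(F)F)C(F)(F)F | starting material
35 | C8=C9 lithium enolate of 33 (formed in the flask) | [Li+].COc1cc(C(=O)O[C@@]2(C(C)C)CC[C@]3(C)CC([O-])=C(C)C[C@H](O[Si](C)(C)C(C)(C)C)[C@H]32)ccc1O[Si](C)(C)C(C)(C)C | intermediate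
36 | C8=C9 enol triflate | COc1cc(C(=O)O[C@@]2(C(C)C)CC[C@]3(C)CC(OS(=O)(=O)C(F)(F)F)=C(C)C[C@H](O[Si](C)(C)C(C)(C)C)[C@H]32)ccc1O[Si](C)(C)C(C)(C)C | intermediate
37 | C8=C9 alkene, bis-silyl ether | COc1cc(C(=O)O[C@@]2(C(C)C)CC[C@]3(C)CC=C(C)C[C@H](O[Si](C)(C)C(C)(C)C)[C@H]32)ccc1O[Si](C)(C)C(C)(C)C | intermediate
38 | 4β-O-vanilloyl-6α-hydroxy C8=C9 alkene | COc1cc(C(=O)O[C@@]2(C(C)C)CC[C@]3(C)CC=C(C)C[C@H](O)[C@H]32)ccc1O | intermediate
39 | 3-chloroperoxybenzoic acid | O=C(OO)c1cccc(Cl)c1 | starting material
40 | CNP0315707.1, the 4β-O-vanilloyl 8α,9α-epoxy 6α-ol with (1R)-configured quaternary carbon | COc1cc(C(=O)O[C@@]2(C(C)C)CC[C@]3(C)C[C@@H]4O[C@]4(C)C[C@H](O)[C@H]32)ccc1O | target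

Total step count: 19
Longest linear sequence: 17 steps (steps 1–11 and 14–19); steps 12 and 13 prepare the acyl donor.

Steps most likely to fail

Step 9. The C4 alkoxide may drive a competing shift of C3 onto C5 (giving an acylcyclopentane), and base may open the β-hydroxy ketone product by retro-aldol cleavage or epimerise C5. The fallback sets out from 20 and blocks O4 first. Et3SiOTf with 2,6-lutidine at −78 °C should silylate the C4 hydroxyl, since the C6 hydroxyl is shielded by the adjacent quaternary C1, giving the C4 triethylsilyl ether of the mesylate F1. The same KOt-Bu shift, now with only the C6 hydroxyl able to push, gives the β-silyloxy ketone F2, which cannot undergo retro-aldol cleavage. Desilylation with Bu4NF/AcOH returns to 22.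

Step 14. Acyl transfer to the very hindered tertiary alkoxide may be outrun by migration of the neighbouring silyl group from O6 to O4, which would leave the wrong oxygen free. The fallback sets out from 23 and uses an ether that cannot migrate. NaH, 4-methoxybenzyl chloride and Bu4NI in DMF alkylate the secondary hydroxyl to give the 6α-O-(4-methoxybenzyl) ether F3. The same alkoxide acylation with 30 gives the C4 ester F4. DDQ in buffered wet CH2Cl2 frees the C6 hydroxyl to give the hydroxy ester F5, and silylation as in step 11 returns to 32.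

Step 16. Enolisation may go toward C10 and not C8 (poor regioselectivity), giving the C9=C10 triflate and, after reduction, the wrong alkene. The fallback sets out from 33 and replaces enolate chemistry by reduction and elimination. NaBH4 in MeOH at 0 °C gives the C9 alcohol F6. Dehydration toward the tertiary C8–H (Zaitsev orientation) is done with the Burgess reagent if C8–H and the C9 oxygen are syn, or with Martin sulfurane if they are anti, and returns to 37.

Further compounds
F1 | step 9 | 4β-O-triethylsilyl ether of mesylate 20 | CC[Si](CC)(CC)O[C@@]1(C(C)C)CC[C@]2(C)CC3(OCCO3)[C@@H](C)C[C@]2(O)[C@H]1OS(C)(=O)=O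
F2 | step 9 | 4β-O-triethylsilyl ether of hydroxy ketone 22 | CC[Si](CC)(CC)O[C@@]1(C(C)C)CC[C@]2(C)CC3(OCCO3)[C@@H](C)CC(=O)[C@H]21
F3 | step 14 | 6α-O-(4-methoxybenzyl) ether of diol 23 | O[C@@]1(C(C)C)CC[C@]2(C)CC3(OCCO3)[C@@H](C)C[C@H](OCc4ccc(OC)cc4)[C@H]21
F4 | step 14 | 4β-O-[4-(tert-butyldimethylsilyloxy)-3-methoxybenzoyl] ester of F3 | COc1cc(C(=O)O[C@@]2(C(C)C)CC[C@]3(C)CC4(OCCO4)[C@@H](C)C[C@H](OCc5ccc(OC)cc5)[C@H]32)ccc1O[Si](C)(C)C(C)(C)C
F5 | step 14 | 6α-hydroxy 4β-ester (acetal and aryl silyl ether kept) | COc1cc(C(=O)O[C@@]2(C(C)C)CC[C@]3(C)CC4(OCCO4)[C@@H](C)C[C@H](O)[C@H]32)ccc1O[Si](C)(C)C(C)(C)C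
F6 | step 16 | C9 alcohol from ketone 33 (C8 and C9 configuration open) | COc1cc(C(=O)O[C@@]2(C(C)C)CC[C@]3(C)CC(O)C(C)C[C@H](O[Si](C)(C)C(C)(C)C)[C@H]32)ccc1O[Si](C)(C)C(C)(C)C
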